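# Proposed total synthesis of CNP0258430.1 through a cyclopropane relay

Atom numbering used throughout (germacrane numbering): C1 furanone carbonyl; C2=C3 furanone alkene, C3 on the ring oxygen; C4 (methyl C15)=C5; C6 acyloxy carbon; C7; C8 lactone oxygen; C9; C10 (methyl C14, ring oxygen); C11; C12 lactone carbonyl; C13 exocyclic methylene.

## The problem

The target is a ten-membered carbocycle (C1–C10) bridged by an oxygen between C3 and C10, so that C10–C1(=O)–C2=C3–O is a 3(2H)-furanone, and fused at C7–C8 to a trans α-methylidene-γ-butyrolactone (C11–C13). A Z-trisubstituted alkene C4=C5 is conjugated to the furanone, and C6 carries a (2S,3S)-2,3-dimethyloxirane-2-carboxylate (epoxyangelate) ester. The three contiguous centres 6S, 7R and 8S can be relayed from one another. The oxygenated quaternary C10 (S) is insulated from them by the C9 methylene and needs its own source, as do the two epoxide centres of the acid. The methylidene lactone, the furanone (a vinylogous ester), the glycidic ester and the allylic C6 ester forbid strong base, nucleophilic amines and Lewis acids late in the route. The medium ring must be closed against transannular strain without loss of the Z geometry at C4=C5. The enabling feature is that C11 is bonded to C7, C7 lies next to the allylic, oxygen-bearing C6, and C12 hangs on the C8 oxygen. A carbene at C11, tethered as a C8 ester, can therefore bridge the C6=C7 alkene of a diene, and the temporary C6–C11 bond can afterwards be exchanged for the C6–O bond with inversion.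

## Retrosynthesis

**Furanone (31 ⇒ 30).** The C3–O bond of the furanone is cut and the C1 carbonyl is traced to an alkyne carbon, giving the γ-hydroxy ynone 30. Forming the furanone before ring closure would force a macrocyclisation beside a vinylogous ester, whereas the ynone reuses the alkyne that closes the ring. The precursor has one ring and one bridge fewer. The forward reaction must be a neutral, amine-free cycloisomerisation, because the methylidene lactone is already present.

**Ten-membered ring (30 ⇒ 29 ⇒ 28).** The C2–C3 bond is cut. Closure at C4=C5 by metathesis would have to set a Z-trisubstituted alkene in a medium ring, and closure at C7–C8 or C9–C10 would create a ring stereocentre in the cyclisation. The C2–C3 cut creates only a carbinol (29) that is oxidised away. The precursor 28 is acyclic, with an iodoalkyne and a Z enal held near each other by the Z alkene. The forward step must add to the aldehyde alone, at high dilution.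

**Functional-group adjustments (28 ⇒ 27 ⇒ 26 ⇒ 25).** Enal 28 comes from diol 27, 27 from bis-silyl ether 26, and iodoalkyne 26 from alkynylsilane 25. No skeletal bond is cut. The order keeps the sensitive Z enal to the last moment before ring closure.

**Methylidene (25 ⇒ 24).** The C11=C13 bond is cut by a Horner–Wadsworth–Emmons methylenation of the α-phosphono lactone 24. Enolate methylenation of a plain lactone would need strong base on a molecule with an allylic ester. The phosphonate makes the step a mild carbonate-mediated one, and it is the second acceptor that the preceding ring opening needs.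

**C6 ester with inversion (24 ⇒ 19 + 23).** The C6–O bond is cut and the C6–C11 bond is redrawn, leading to the vinylcyclopropane-fused lactone 19 and the epoxy acid 23. Esterifying a C6 carbinol is the obvious neighbour, but it would require C6 to be set separately. Here C6 is set in the cyclopropanation and inverted in the opening. A lactone alone would not activate the cyclopropane enough for a carboxylate, so C11 carries the phosphonate as well. The forward reaction must be a direct displacement, not an ionisation.

**Cyclopropane and lactone (19 ⇒ 18).** The C7–C11 and C6–C11 bonds are cut together, giving the dienyl diazo(phosphono)acetate 18. One step builds two rings, two skeletal bonds and the C6/C7 pair (plus the temporary C11 centre) from the single C8 centre. The forward reaction must select the C6=C7 alkene and the face set by C8.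

**Diazo ester (18 ⇒ 17 ⇒ 15 + 16).** Diazo transfer and the ester C–O bond lead back to dienol 15 and acid 16. Both steps are routine and neutral enough for a doubly allylic alcohol.

**C7–C8 bond (15 ⇒ 12 + 5).** The allylic carbinol is cut between C7 and C8, giving enyne 12 and aldehyde 5. Hydrometalation of the terminal alkyne sets the E geometry at C6=C7, and a chiral ligand sets C8. The two halves are of similar size.

**Aldehyde (5 ⇒ 4 ⇒ 3 ⇒ 1 + 2).** Alkene cleavage and the C9–C10 bond lead to ynone 1 and allylboronate 2. A chiral-pool hydroxy acid would secure C10 but costs about five more steps. The catalytic allylation reaches 5 in three steps. A minor C10 enantiomer becomes a separable diastereomer once C8 is set by reagent control.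

**Enyne (12 ⇒ 11 ⇒ 9 + 10; 9 ⇒ 8 ⇒ 6).** The C5–C6 bond is cut by a Sonogashira coupling of iodide 9 with alkyne 10. Iodide 8 comes from alcohol 6 by carbometalation and iodination, which fixes the Z geometry of C4=C5 at the outset.

**Acid (23 ⇒ 22 ⇒ 21 ⇒ 20).** The epoxide is traced to the Z allylic alcohol 21 from acid 20. The Z alkene gives the cis relation of the epoxide substituents, and the tartrate gives the absolute sense.

## Roads not taken

**Alternative 1:** The C6–C7 bond is cut, and the ten-membered ring is traced to the thirteen-membered diallyl ether A1, in which oxygen links C6 and C13. Deprotonation of A1 at C6 would start a [2,3]-Wittig shift that forms C6–C7, cleaves O–C13 and contracts the ring to A2, with a C6 hydroxyl and a C7 isopropenyl group.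
- Merits: the medium ring arises by contraction of a larger, easier ring. C6 and C7 are made together through an ordered five-membered transition state. The furanone and C10 are already in place, and the C6 hydroxyl is ready for acylation.
- Weak points: the base must choose C6–H over the equally allylic, oxygen-flanked C13–H2. It must also spare the electrophilic furanone. The sense at C6 and C7 relative to C8 and C10 depends on a macrocyclic transition state that is hard to predict. The isopropenyl group must afterwards be oxidised at C12 in the presence of the C15 allylic methyl, then lactonised and methylenated.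
- Comparison: this road is better at ring formation, since it has no strained cycloalkyne closure, and it delivers the C6 oxygen directly. The chosen plan sets against this a stereospecific relay of C6 and C7 from one acyclic centre, and C11–C12 at the lactone oxidation level from the key step on.

**Alternative 2:** The O–C10 and C9–C10 bonds are cut, and the carbocycle is traced to the dihydropyran diazoketone A3, whose ring oxygen joins C3 and C7. A copper carbenoid at C10 would be captured by that oxygen. The oxonium ylide would undergo a [2,3]-shift of the C7-bound silyloxyvinyl group, forming O–C10 and C9–C10, cleaving O–C7 and giving the oxa-bridged bicyclic ketone A4.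
- Merits: the oxygen bridge, the quaternary C10 and the ten-membered ring all arise in one step from a six-membered ring that is easy to make in defined form. No macrocyclisation is needed.
- Weak points: the electron-rich silyl enol ether of A3 is itself a good carbenoid acceptor. A [1,2]-shift and C–H insertion also compete. A4 lacks C11–C13 and the C7 and C8 stereocentres, so C7 must be alkylated, C8 reduced, the lactone closed and methylenated, and C2–C3 dehydrogenated. All of this happens late, under transannular control.
- Comparison: this road is clearly shorter to the bicyclic core, and better in that respect. The chosen plan answers with predictable acyclic control of C6–C8 and a lactone that exists from the key step.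

**Alternative 3:** The C2–C3 and C4–C5 bonds are cut as a two-carbon insertion, leading to the lactone-fused cyclooctenone A5 and the siloxypropyne A6. AgN(SO2CF3)2 would promote (2+2) addition of A6 across the C2=C5 enone alkene of A5. Heating would then open the four-membered ring by conrotatory cleavage of C2–C5, giving the ten-membered siloxy dienone A7.
- Merits: the lactone and the C6, C7, C8 and C10 centres are fixed before ring expansion. A7 is only a furanone closure, an acylation and a methylenation away from the target.
- Weak points: A5 is an eight-membered ring with four stereocentres and is a demanding target in itself. The (2+2) step is established for unhindered enones, whereas here C5 is flanked by a silyloxy-bearing C6 and the α′ carbon is quaternary. The conrotatory opening must also deliver the Z geometry at C4=C5 within a ten-membered ring.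
- Comparison: the endgame is shorter and needs no inverting displacement, which is better. The chosen plan sets against this simple commercial building blocks and no eight-membered intermediate. It pays with a strained ring closure and an unprecedented cyclopropane opening.

Key step: step 11

## Route

Remark on the chemistry (assumption): the facial sense of the catalytic enantioselective addition in step 8 is assigned from the usual transition-state model of this catalyst family. The required outcome is Re-face alkenylation of 5, and the antipodal ligand would be used if the model proved misleading for these substrates. The enantiomer of the chiral diol in step 1 is chosen for the required Si-face allylation of 1.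

Step 1
Reactants: 1 4-(trimethylsilyl)but-3-yn-2-one; 2 allyldiisopropoxyborane
Product: 3 (3S)-3-methyl-1-(trimethylsilyl)hex-5-en-1-yn-3-ol
Conditions: 3,3'-Br2-BINOL (15 mol %, enantiomer giving (S)-3), PhMe/PhCF3, −35 °C; aq. work-up
Reagents that add atoms: none
Why: Chiral-diol-catalysed asymmetric allylboration of a methyl ketone; exchange of an isopropoxy group gives a chiral allylboronate that transfers allyl through a closed chair transition state to the Si face, the alkynyl group acting as the unsaturated large substituent, which sets C10 (S).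

Step 2
Reactants: 3 (3S)-3-methyl-1-(trimethylsilyl)hex-5-en-1-yn-3-ol
Product: 4 triethyl{[(3S)-3-methyl-1-(trimethylsilyl)hex-5-en-1-yn-3-yl]oxy}silane
Conditions: TESOTf, 2,6-lutidine, CH2Cl2, −78 → 0 °C
Reagents that add atoms: triethylsilyl trifluoromethanesulfonate, CC[Si](CC)(CC)OS(=O)(=O)C(F)(F)F
Why: Silylation of a hindered tertiary alcohol with a silyl triflate; the ether prevents retro-aldol cleavage after step 3 and O–H insertion in the key step.

Step 3
Reactants: 4 triethyl{[(3S)-3-methyl-1-(trimethylsilyl)hex-5-en-1-yn-3-yl]oxy}silane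
Product: 5 (3S)-3-methyl-3-[(triethylsilyl)oxy]-5-(trimethylsilyl)pent-4-ynal
Conditions: OsO4 (2 mol %), NaIO4, 2,6-lutidine, dioxane/H2O, rt
Reagents that add atoms: sodium periodate, [Na+].[O-]I(=O)(=O)=O; water, O
Why: Lemieux–Johnson cleavage; osmium tetroxide dihydroxylates the terminal alkene and leaves the silylalkyne alone, periodate cleaves the diol, and the lutidine buffer protects the TES ether.

Step 4
Reactants: 6 propargyl alcohol
Product: 8 (2Z)-3-iodo-2-methylprop-2-en-1-ol, via alkenylmagnesium alkoxide 7 (not isolated)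
Conditions: MeMgBr (2.5 equiv), CuI (10 mol %), THF, −10 °C → rt; then I2, −78 → 0 °C
Reagents that add atoms: methylmagnesium bromide, C[Mg]Br; iodine, II
Why: Copper-catalysed anti-carbomagnesiation of the propargylic alkoxide places methyl (C15) on C4 and magnesium on C5 cis to the CH2O group in a five-membered chelate; iodinolysis with retention gives the Z iodide and so fixes the C4=C5 geometry.

Step 5
Reactants: 8 (2Z)-3-iodo-2-methylprop-2-en-1-ol
Product: 9 tert-butyl{[(2Z)-3-iodo-2-methylprop-2-en-1-yl]oxy}dimethylsilane
Conditions: TBSCl, imidazole, DMF, rt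
Reagents that add atoms: tert-butyldimethylsilyl chloride, CC(C)(C)[Si](C)(C)Cl
Why: Standard silylation of a primary alcohol; the TBS ether survives the organometallic and carbenoid steps.

Step 6
Reactants: 9 tert-butyl{[(2Z)-3-iodo-2-methylprop-2-en-1-yl]oxy}dimethylsilane; 10 ethynyltrimethylsilane
Product: 11 tert-butyldimethyl{[(2Z)-2-methyl-5-(trimethylsilyl)pent-2-en-4-yn-1-yl]oxy}silane
Conditions: Pd(PPh3)2Cl2 (2 mol %), CuI (4 mol %), Et3N, THF, rt
Reagents that add atoms: none
Why: Sonogashira coupling of an alkenyl iodide, which proceeds with retention of the alkene geometry and forms C5–C6.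

Step 7
Reactants: 11 tert-butyldimethyl{[(2Z)-2-methyl-5-(trimethylsilyl)pent-2-en-4-yn-1-yl]oxy}silane
Product: 12 tert-butyldimethyl{[(2Z)-2-methylpent-2-en-4-yn-1-yl]oxy}silane
Conditions: K2CO3 (cat.), MeOH, 0 °C → rt
Reagents that add atoms: none
Why: Methanolysis of the alkynyl C–Si bond; the TBS ether is stable to these conditions.

Step 8
Reactants: 12 tert-butyldimethyl{[(2Z)-2-methylpent-2-en-4-yn-1-yl]oxy}silane; 5 (3S)-3-methyl-3-[(triethylsilyl)oxy]-5-(trimethylsilyl)pent-4-ynal
Product: 15 (3S,5S,6E,8Z)-10-{[tert-butyl(dimethyl)silyl]oxy}-3,9-dimethyl-3-[(triethylsilyl)oxy]-1-(trimethylsilyl)deca-6,8-dien-1-yn-5-ol, via dienylborane 13 (not isolated), via dienylzinc 14 (not isolated)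
Conditions: Cy2BH, PhMe/hexane, 0 °C → rt; Me2Zn, −78 °C; (+)-MIB [(+)-3-exo-morpholinoisoborneol] (10 mol %), then 5, −20 → 0 °C
Reagents that add atoms: none
Why: Syn hydroboration of the terminal alkyne gives the E dienylborane, boron-to-zinc exchange gives the dienylzinc, and amino-alcohol-catalysed alkenylzinc addition to the aldehyde forms C7–C8; the ligand enantiomer is chosen for Re-face delivery, which sets C8 (S) under reagent control because C10 is too remote to interfere.

Step 9
Reactants: 15 dienol (8S,10S); 16 (diethoxyphosphoryl)acetic acid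
Product: 17 (3S,5S,6E,8Z)-10-{[tert-butyl(dimethyl)silyl]oxy}-3,9-dimethyl-3-[(triethylsilyl)oxy]-1-(trimethylsilyl)deca-6,8-dien-1-yn-5-yl (diethoxyphosphoryl)acetate
Conditions: DCC, DMAP (10 mol %), CH2Cl2, 0 °C → rt
Reagents that add atoms: none
Why: Steglich esterification under neutral conditions that do not ionise the doubly allylic alcohol; C8 is untouched.

Step 10
Reactants: 17 dienyl (diethoxyphosphoryl)acetate
Product: 18 (3S,5S,6E,8Z)-10-{[tert-butyl(dimethyl)silyl]oxy}-3,9-dimethyl-3-[(triethylsilyl)oxy]-1-(trimethylsilyl)deca-6,8-dien-1-yn-5-yl diazo(diethoxyphosphoryl)acetate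
Conditions: p-ABSA, DBU, MeCN, 0 °C → rt
Reagents that add atoms: 4-acetamidobenzenesulfonyl azide, CC(=O)Nc1ccc(cc1)S(=O)(=O)N=[N+]=[N-]
Why: Regitz diazo transfer to the acidic phosphonoacetate methylene.

Step 11
Reactants: 18 dienyl diazo(diethoxyphosphoryl)acetate
Product: 19 diethyl [(1R,4S,5S,6R)-6-[(1Z)-3-{[tert-butyl(dimethyl)silyl]oxy}-2-methylprop-1-en-1-yl]-4-{(2S)-2-methyl-2-[(triethylsilyl)oxy]-4-(trimethylsilyl)but-3-yn-1-yl}-2-oxo-3-oxabicyclo[3.1.0]hexan-1-yl]phosphonate
Conditions: Rh2(OAc)4 (2 mol %), PhMe, 80 °C, slow addition of 18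
Reagents that add atoms: none
Why: Dirhodium tetraacetate (divalent rhodium) expels nitrogen from the diazo ester, and the electrophilic carbenoid at C11 adds to the nearer C6=C7 alkene in a concerted, asynchronous (2+1) addition. The closest known reaction type is the intramolecular cyclopropanation of allylic diazoacetates, diazomalonates and diazophosphonoacetates to 3-oxabicyclo[3.1.0]hexan-2-ones. The γ-lactone closes by C7–C11 bond formation through the five-atom tether C11–C12–O–C8–C7, and the cyclopropane closes in the same event by C6–C11 bond formation. The addition is suprafacial on the E alkene, so C5 ends exo on the cyclopropane and C6 and C7 are set as a pair; C11 follows from the obligatory cis ring fusion. The sense of this pair relative to C8 is set by the C8 centre, whose bulky C9–C10 chain should take the exo position on the convex face of the forming bicycle, anti to the cyclopropane, which is the trans relation of C6 and C9 on the lactone. The step needs site selectivity: the C4=C5 alkene could be reached only through a seven-membered ring, the C9 methylene is neopentyl and unactivated toward C–H insertion, the alkyne is remote and silyl-capped, and both hydroxyls are silylated. Slow addition keeps the diazo concentration low and suppresses carbene dimerisation and dipolar cycloaddition of the diazo group to the diene.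

Step 12
Reactants: 20 angelic acid
Product: 21 (2Z)-2-methylbut-2-en-1-ol
Conditions: LiAlH4, Et2O, 0 °C
Reagents that add atoms: none
Why: Hydride reduction of the unsaturated acid to the allylic alcohol without change of the Z geometry.

Step 13
Reactants: 21 (2Z)-2-methylbut-2-en-1-ol
Product: 22 [(2R,3S)-2,3-dimethyloxiran-2-yl]methanol
Conditions: Ti(OiPr)4 (10 mol %), D-(−)-diethyl tartrate (12 mol %), t-BuOOH, 4 Å MS, CH2Cl2, −20 °C
Reagents that add atoms: tert-butyl hydroperoxide, CC(C)(C)OO
Why: Sharpless asymmetric epoxidation; the D-tartrate complex delivers oxygen to the face that gives the (2R,3S) epoxy alcohol, and the cis relation of the C3 methyl and the hydroxymethyl group comes from the Z alkene.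

Step 14
Reactants: 22 [(2R,3S)-2,3-dimethyloxiran-2-yl]methanol
Product: 23 (2S,3S)-2,3-dimethyloxirane-2-carboxylic acid
Conditions: TEMPO (20 mol %), PhI(OAc)2 (2.2 equiv), MeCN/H2O, rt
Reagents that add atoms: water, O
Why: Oxoammonium oxidation of the primary alcohol through the aldehyde hydrate to the acid; no stereocentre is touched, and the C2 descriptor changes from R to S only because the substituent priorities change.

Step 15
Reactants: 19 cyclopropane-fused phosphono lactone; 23 (2S,3S)-2,3-dimethyloxirane-2-carboxylic acid
Product: 24 (1S,2Z)-4-{[tert-butyl(dimethyl)silyl]oxy}-1-[(2S,3R)-4-(diethoxyphosphoryl)-2-{(2S)-2-methyl-2-[(triethylsilyl)oxy]-4-(trimethylsilyl)but-3-yn-1-yl}-5-oxooxolan-3-yl]-3-methylbut-2-en-1-yl (2S,3S)-2,3-dimethyloxirane-2-carboxylate (C11 epimers)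
Conditions: 23 (3 equiv), Cs2CO3 (0.5 equiv), DMF, 60 °C
Reagents that add atoms: none
Why: Proposed new method: the cyclopropane of 19 carries two acceptors on C11 (lactone carbonyl and phosphonate) and a secondary allylic C6, so the cesium carboxylate of 23 should attack C6 anti to the C6–C11 bond in an SN2-type homoconjugate addition, the bond electrons leaving into the phosphonate-stabilised lactone enolate, which the excess acid protonates; inversion gives 6S and frees C11 as the lactone α-carbon; attack at the ring-fusion carbon C7 would give a six-membered lactone and is hindered, SN2′ attack at C4 meets a fully substituted carbon, and without a Lewis acid the bond cannot ionise; the closest known reaction type is the inverting ring opening of cyclopropane-1,1-dicarboxylates, 2-vinylcyclopropane-1,1-diesters and 1-acyl-2-oxo-3-oxabicyclo[3.1.0]hexanes by amines, thiolates, azide and phenoxides.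

Step 16
Reactants: 24 α-phosphono lactone ester
Product: 25 (1S,2Z)-4-{[tert-butyl(dimethyl)silyl]oxy}-3-methyl-1-[(2S,3R)-4-methylidene-2-{(2S)-2-methyl-2-[(triethylsilyl)oxy]-4-(trimethylsilyl)but-3-yn-1-yl}-5-oxooxolan-3-yl]but-2-en-1-yl (2S,3S)-2,3-dimethyloxirane-2-carboxylate
Conditions: aq. HCHO (methanol-free), K2CO3, THF, 0 °C
Reagents that add atoms: formaldehyde, C=O
Why: Horner–Wadsworth–Emmons olefination of an α-phosphono lactone with formaldehyde; both C11 epimers converge on the methylidene lactone, and cold carbonate leaves the esters and the silyl groups in place.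

Step 17
Reactants: 25 methylidene lactone with alkynylsilane
Product: 26 (1S,2Z)-4-{[tert-butyl(dimethyl)silyl]oxy}-1-[(2S,3R)-2-{(2S)-4-iodo-2-methyl-2-[(triethylsilyl)oxy]but-3-yn-1-yl}-4-methylidene-5-oxooxolan-3-yl]-3-methylbut-2-en-1-yl (2S,3S)-2,3-dimethyloxirane-2-carboxylate
Conditions: NIS, AgNO3 (20 mol %), DMF, rt, dark
Reagents that add atoms: N-iodosuccinimide, O=C1CCC(=O)N1I
Why: Silver-catalysed iododesilylation of an alkynylsilane through the silver acetylide; any alkyne that lost its silyl group in step 16 is iodinated in the same way.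

Step 18
Reactants: 26 iodoalkyne bis-silyl ether
Product: 27 (1S,2Z)-4-hydroxy-1-{(2S,3R)-2-[(2S)-2-hydroxy-4-iodo-2-methylbut-3-yn-1-yl]-4-methylidene-5-oxooxolan-3-yl}-3-methylbut-2-en-1-yl (2S,3S)-2,3-dimethyloxirane-2-carboxylate
Conditions: HF·pyridine, pyridine, THF, 0 °C → rt
Reagents that add atoms: none
Why: Buffered fluoride cleavage of the primary TBS and tertiary TES ethers under non-basic conditions, which avoids acyl migration from O6 to O3 and conjugate addition to the lactone.

Step 19
Reactants: 27 iodoalkyne diol
Product: 28 (1S,2Z)-1-{(2S,3R)-2-[(2S)-2-hydroxy-4-iodo-2-methylbut-3-yn-1-yl]-4-methylidene-5-oxooxolan-3-yl}-3-methyl-4-oxobut-2-en-1-yl (2S,3S)-2,3-dimethyloxirane-2-carboxylate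
Conditions: MnO2 (activated, excess), CH2Cl2, rt
Reagents that add atoms: none
Why: Chemoselective oxidation of the primary allylic alcohol; the tertiary alcohol is inert and the neutral heterogeneous conditions should preserve the Z enal, which is used at once.

Step 20
Reactants: 28 iodoalkyne enal
Product: 29 (6S,7R,8S,10S)-3,10-dihydroxygermacra-4(Z),11(13)-dien-1-yn-12,8-olide 6-[(2S,3S)-2,3-dimethyloxirane-2-carboxylate] (C3 epimers)
Conditions: CrCl2 (6 equiv), NiCl2 (1 mol %), THF/DMF, rt, high dilution
Reagents that add atoms: none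
Why: Nozaki–Hiyama–Kishi reaction; divalent chromium converts the C–I bond into an alkynylchromium species that adds only to the aldehyde, forming C2–C3 and closing the ten-membered ring; the Z alkene and the trans lactone hold the two ends near each other, and both C3 epimers are used.

Step 21
Reactants: 29 macrocyclic propargylic alcohol
Product: 30 (6S,7R,8S,10S)-10-hydroxy-3-oxogermacra-4(Z),11(13)-dien-1-yn-12,8-olide 6-[(2S,3S)-2,3-dimethyloxirane-2-carboxylate]
Conditions: Dess–Martin periodinane, NaHCO3, CH2Cl2, 0 °C → rt
Reagents that add atoms: none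
Why: Buffered oxidation of the secondary propargylic, allylic alcohol to the cross-conjugated ynone; the tertiary C10 alcohol cannot be oxidised.

Step 22
Reactants: 30 γ-hydroxy ynone
Product: 31 target CNP0258430.1, (6S,7R,8S,10S)-3,10-epoxy-1-oxogermacra-2,4(Z),11(13)-trien-12,8-olide 6-[(2S,3S)-2,3-dimethyloxirane-2-carboxylate]
Conditions: (p-CF3C6H4)3PAuCl (5 mol %), AgOTf (5 mol %), PhMe, rt
Reagents that add atoms: none
Why: Cycloisomerisation of a γ-hydroxy ynone to a 3(2H)-furanone under cationic monovalent gold: the activated alkyne is formally hydrated at C1 and the C10 hydroxyl condenses on the C3 carbonyl across the ring; no amine is present to add to the methylidene lactone, and C10 keeps its configuration because its C–O bond is never broken.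

## Compound list

1 | 4-(trimethylsilyl)but-3-yn-2-one | CC(=O)C#C[Si](C)(C)C | starting material
2 | allyldiisopropoxyborane (diisopropyl allylboronate) | C=CCB(OC(C)C)OC(C)C | starting material
3 | (3S)-3-methyl-1-(trimethylsilyl)hex-5-en-1-yn-3-ol | C=CC[C@](C)(O)C#C[Si](C)(C)C | intermediate
4 | triethyl{[(3S)-3-methyl-1-(trimethylsilyl)hex-5-en-1-yn-3-yl]oxy}silane | C=CC[C@](C)(O[Si](CC)(CC)CC)C#C[Si](C)(C)C | intermediate
5 | (3S)-3-methyl-3-[(triethylsilyl)oxy]-5-(trimethylsilyl)pent-4-ynal | O=CC[C@](C)(O[Si](CC)(CC)CC)C#C[Si](C)(C)C | intermediate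
6 | propargyl alcohol (prop-2-yn-1-ol) | C#CCO | starting material
7 | bromomagnesium (2Z)-3-(bromomagnesio)-2-methylprop-2-en-1-olate | Br[Mg]OC/C(C)=C\[Mg]Br | intermediate (not isolated)
8 | (2Z)-3-iodo-2-methylprop-2-en-1-ol | OC/C(C)=C\I | intermediate
9 | tert-butyl{[(2Z)-3-iodo-2-methylprop-2-en-1-yl]oxy}dimethylsilane | CC(C)(C)[Si](C)(C)OC/C(C)=C\I | intermediate
10 | ethynyltrimethylsilane | C#C[Si](C)(C)C | starting material
11 | tert-butyldimethyl{[(2Z)-2-methyl-5-(trimethylsilyl)pent-2-en-4-yn-1-yl]oxy}silane | CC(C)(C)[Si](C)(C)OC/C(C)=C\C#C[Si](C)(C)C | intermediate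
12 | tert-butyldimethyl{[(2Z)-2-methylpent-2-en-4-yn-1-yl]oxy}silane | CC(C)(C)[Si](C)(C)OC/C(C)=C\C#C | intermediate
13 | [(1E,3Z)-5-{[tert-butyl(dimethyl)silyl]oxy}-4-methylpenta-1,3-dien-1-yl]dicyclohexylborane | CC(C)(C)[Si](C)(C)OC/C(C)=C\C=C\B(C1CCCCC1)C1CCCCC1 | intermediate (not isolated)
14 | [(1E,3Z)-5-{[tert-butyl(dimethyl)silyl]oxy}-4-methylpenta-1,3-dien-1-yl](methyl)zinc | C[Zn]/C=C/C=C(C)\CO[Si](C)(C)C(C)(C)C | intermediate (not isolated)
15 | (3S,5S,6E,8Z)-10-{[tert-butyl(dimethyl)silyl]oxy}-3,9-dimethyl-3-[(triethylsilyl)oxy]-1-(trimethylsilyl)deca-6,8-dien-1-yn-5-ol (8S,10S in target numbering) | O[C@@H](C[C@](C)(O[Si](CC)(CC)CC)C#C[Si](C)(C)C)/C=C/C=C(C)\CO[Si](C)(C)C(C)(C)C | intermediate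
16 | (diethoxyphosphoryl)acetic acid | OC(=O)CP(=O)(OCC)OCC | starting material
17 | (3S,5S,6E,8Z)-10-{[tert-butyl(dimethyl)silyl]oxy}-3,9-dimethyl-3-[(triethylsilyl)oxy]-1-(trimethylsilyl)deca-6,8-dien-1-yn-5-yl (diethoxyphosphoryl)acetate | CCOP(=O)(OCC)CC(=O)O[C@@H](C[C@](C)(O[Si](CC)(CC)CC)C#C[Si](C)(C)C)/C=C/C=C(C)\CO[Si](C)(C)C(C)(C)C | intermediate
18 | (3S,5S,6E,8Z)-10-{[tert-butyl(dimethyl)silyl]oxy}-3,9-dimethyl-3-[(triethylsilyl)oxy]-1-(trimethylsilyl)deca-6,8-dien-1-yn-5-yl diazo(diethoxyphosphoryl)acetate | CCOP(=O)(OCC)C(=[N+]=[N-])C(=O)O[C@@H](C[C@](C)(O[Si](CC)(CC)CC)C#C[Si](C)(C)C)/C=C/C=C(C)\CO[Si](C)(C)C(C)(C)C | intermediate (precursor of the key step)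
19 | diethyl [(1R,4S,5S,6R)-6-[(1Z)-3-{[tert-butyl(dimethyl)silyl]oxy}-2-methylprop-1-en-1-yl]-4-{(2S)-2-methyl-2-[(triethylsilyl)oxy]-4-(trimethylsilyl)but-3-yn-1-yl}-2-oxo-3-oxabicyclo[3.1.0]hexan-1-yl]phosphonate | O=C1O[C@@H](C[C@](C)(O[Si](CC)(CC)CC)C#C[Si](C)(C)C)[C@@H]2[C@@H](/C=C(C)\CO[Si](C)(C)C(C)(C)C)[C@]12P(=O)(OCC)OCC | intermediate (product of the key step)
20 | angelic acid, (2Z)-2-methylbut-2-enoic acid | C/C=C(/C)C(=O)O | starting material
21 | (2Z)-2-methylbut-2-en-1-ol | C/C=C(/C)CO | intermediate
22 | [(2R,3S)-2,3-dimethyloxiran-2-yl]methanol | OC[C@@]1(C)O[C@H]1C | intermediate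
23 | (2S,3S)-2,3-dimethyloxirane-2-carboxylic acid | OC(=O)[C@@]1(C)O[C@H]1C | intermediate
24 | (1S,2Z)-4-{[tert-butyl(dimethyl)silyl]oxy}-1-[(2S,3R)-4-(diethoxyphosphoryl)-2-{(2S)-2-methyl-2-[(triethylsilyl)oxy]-4-(trimethylsilyl)but-3-yn-1-yl}-5-oxooxolan-3-yl]-3-methylbut-2-en-1-yl (2S,3S)-2,3-dimethyloxirane-2-carboxylate, both epimers at the phosphonate carbon C11 | CCOP(=O)(OCC)C1C(=O)O[C@@H](C[C@](C)(O[Si](CC)(CC)CC)C#C[Si](C)(C)C)[C@@H]1[C@@H](OC(=O)[C@@]2(C)O[C@H]2C)/C=C(C)\CO[Si](C)(C)C(C)(C)C | intermediate
25 | (1S,2Z)-4-{[tert-butyl(dimethyl)silyl]oxy}-3-methyl-1-[(2S,3R)-4-methylidene-2-{(2S)-2-methyl-2-[(triethylsilyl)oxy]-4-(trimethylsilyl)but-3-yn-1-yl}-5-oxooxolan-3-yl]but-2-en-1-yl (2S,3S)-2,3-dimethyloxirane-2-carboxylate | C=C1C(=O)O[C@@H](C[C@](C)(O[Si](CC)(CC)CC)C#C[Si](C)(C)C)[C@@H]1[C@@H](OC(=O)[C@@]2(C)O[C@H]2C)/C=C(C)\CO[Si](C)(C)C(C)(C)C | intermediate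
26 | (1S,2Z)-4-{[tert-butyl(dimethyl)silyl]oxy}-1-[(2S,3R)-2-{(2S)-4-iodo-2-methyl-2-[(triethylsilyl)oxy]but-3-yn-1-yl}-4-methylidene-5-oxooxolan-3-yl]-3-methylbut-2-en-1-yl (2S,3S)-2,3-dimethyloxirane-2-carboxylate | C=C1C(=O)O[C@@H](C[C@](C)(O[Si](CC)(CC)CC)C#CI)[C@@H]1[C@@H](OC(=O)[C@@]2(C)O[C@H]2C)/C=C(C)\CO[Si](C)(C)C(C)(C)C | intermediate
27 | (1S,2Z)-4-hydroxy-1-{(2S,3R)-2-[(2S)-2-hydroxy-4-iodo-2-methylbut-3-yn-1-yl]-4-methylidene-5-oxooxolan-3-yl}-3-methylbut-2-en-1-yl (2S,3S)-2,3-dimethyloxirane-2-carboxylate | C=C1C(=O)O[C@@H](C[C@](C)(O)C#CI)[C@@H]1[C@@H](OC(=O)[C@@]2(C)O[C@H]2C)/C=C(C)\CO | intermediate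
28 | (1S,2Z)-1-{(2S,3R)-2-[(2S)-2-hydroxy-4-iodo-2-methylbut-3-yn-1-yl]-4-methylidene-5-oxooxolan-3-yl}-3-methyl-4-oxobut-2-en-1-yl (2S,3S)-2,3-dimethyloxirane-2-carboxylate | C=C1C(=O)O[C@@H](C[C@](C)(O)C#CI)[C@@H]1[C@@H](OC(=O)[C@@]2(C)O[C@H]2C)/C=C(C)\C=O | intermediate
29 | (6S,7R,8S,10S)-3,10-dihydroxygermacra-4(Z),11(13)-dien-1-yn-12,8-olide 6-[(2S,3S)-2,3-dimethyloxirane-2-carboxylate], both C3 epimers | C=C1C(=O)O[C@H]2C[C@](C)(O)C#CC(O)/C(C)=C\[C@H](OC(=O)[C@@]3(C)O[C@H]3C)[C@H]12 | intermediate
30 | (6S,7R,8S,10S)-10-hydroxy-3-oxogermacra-4(Z),11(13)-dien-1-yn-12,8-olide 6-[(2S,3S)-2,3-dimethyloxirane-2-carboxylate] | C=C1C(=O)O[C@H]2C[C@](C)(O)C#CC(=O)/C(C)=C\[C@H](OC(=O)[C@@]3(C)O[C@H]3C)[C@H]12 | intermediate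
31 | CNP0258430.1, (6S,7R,8S,10S)-3,10-epoxy-1-oxogermacra-2,4(Z),11(13)-trien-12,8-olide 6-[(2S,3S)-2,3-dimethyloxirane-2-carboxylate] | C=C1C(=O)O[C@H]2C[C@]3(C)OC(=CC3=O)/C(C)=C\[C@H](OC(=O)[C@@]3(C)O[C@H]3C)[C@H]12 | target

## Step count and risk

Total step count: 22. Longest linear sequence: 16 steps (from 6 through steps 4–11 and 15–22).

**Step 15 (proposed new method).** The carboxylate is a weak nucleophile, so the displacement may be slow. Forcing it invites ionisation of the C6–C11 bond, which would lose the inversion and allow attack at C4. The phosphonate anion may also re-close onto C6 and reverse the opening.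
Fallback from known chemistry, setting out from 15 and returning at 24:
- Sharpless asymmetric epoxidation of 15 (Ti(OiPr)4, L-(+)-diisopropyl tartrate, t-BuOOH) is the matched case for the 8S carbinol. It touches only the C6=C7 alkene beside the free hydroxyl and should give the (6S,7S,8S) epoxy alcohol F1.
- Steglich esterification with 16 gives the epoxy phosphonoacetate F2.
- Base (NaH, THF, 0 °C) generates the phosphonoacetate anion, which opens the epoxide at C7 in the 5-exo mode with inversion. This gives the hydroxy phosphono lactone F3, in which the C6 oxygen keeps the epoxide configuration and C6–C8 have the array of 24.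
- Yamaguchi esterification of F3 with 23, done without delay to forestall translactonisation, gives 24.

**Step 11 (key step).** Face selection relative to C8 rests on substrate control alone under an achiral catalyst and may be insufficient. C–H insertion at C9, or dipolar cycloaddition of the diazo group before the carbenoid forms, may also intervene.
Fallback, setting out from 15 and returning at 19:
- Acylation with bromoacetyl bromide gives the bromoacetate F4.
- N,N′-ditosylhydrazine and DBU convert it into the diazoacetate F5.
- Cyclopropanation with Rh2(5R-MEPY)4 (the divalent rhodium dimer with four methyl (R)-2-oxopyrrolidine-5-carboxylate ligands) adds catalyst control to substrate control and should give the des-phosphono cyclopropane lactone F6. The enantiomer is chosen because its sense on the parent allyl diazoacetate coincides with the exo arrangement needed here.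
- Deprotonation of F6 at the bridgehead C11 (LDA, −78 °C), trapping with ClP(OEt)2 and oxidation (H2O2) installs the phosphonate with retention and gives 19.

**Step 20.** Ring closure to a strained cycloalkenyne may be slow. Protonation or reduction of the alkynylchromium species, or oligomerisation, may then outrun it.
Fallback, setting out from 25 and returning at 29:
- Buffered fluoride (TBAF, AcOH) removes all three silyl groups and gives the terminal alkyne diol F7.
- MnO2 gives the terminal alkyne enal F8.
- Zn(OTf)2 and Et3N at high dilution generate a zinc acetylide reversibly by C–H metalation, with no low-valent metal present. The nucleophile is regenerated until it closes on the aldehyde to give 29.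

**Step 8.** An α-unbranched aldehyde may give modest facial selectivity, and methyl transfer from zinc may compete.
Fallback, setting out from 12 and 5 and returning at 15:
- The same addition without ligand gives the C8-epimeric dienols F9.
- MnO2 oxidises them to the dienone F10.
- Corey–Bakshi–Shibata reduction with the (R)-oxazaborolidine and catecholborane at −78 °C, with the dienyl group as the large substituent, gives 15.

**Step 22.** Cationic gold may engage other π systems, or the transannular condensation may stall at a hydrated intermediate.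
Fallback, setting out from 30 and returning at 31:
- Excess Et2NH in EtOH, then mild aqueous acid, forms the furanone through the enaminone and also adds amine to C13, giving the amino-adduct furanone F11.
- Quaternisation with MeI and elimination with NaHCO3 restores the methylidene group and gives 31.

## Further compounds

F1 | step 15 | (6S,7S,8S,10S)-6,7-epoxide of dienol 15: (1S,3S)-1-[(2S,3S)-3-[(1Z)-3-{[tert-butyl(dimethyl)silyl]oxy}-2-methylprop-1-en-1-yl]oxiran-2-yl]-3-methyl-3-[(triethylsilyl)oxy]-5-(trimethylsilyl)pent-4-yn-1-ol | O[C@@H](C[C@](C)(O[Si](CC)(CC)CC)C#C[Si](C)(C)C)[C@@H]1O[C@H]1/C=C(C)\CO[Si](C)(C)C(C)(C)C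
F2 | step 15 | (diethoxyphosphoryl)acetate of F1 | CCOP(=O)(OCC)CC(=O)O[C@@H](C[C@](C)(O[Si](CC)(CC)CC)C#C[Si](C)(C)C)[C@@H]1O[C@H]1/C=C(C)\CO[Si](C)(C)C(C)(C)C
F3 | step 15 | 6S-hydroxy analogue of 24 (free C6 alcohol, C11 epimers) | CCOP(=O)(OCC)C1C(=O)O[C@@H](C[C@](C)(O[Si](CC)(CC)CC)C#C[Si](C)(C)C)[C@@H]1[C@@H](O)/C=C(C)\CO[Si](C)(C)C(C)(C)C
F4 | step 11 | bromoacetate of dienol 15 | BrCC(=O)O[C@@H](C[C@](C)(O[Si](CC)(CC)CC)C#C[Si](C)(C)C)/C=C/C=C(C)\CO[Si](C)(C)C(C)(C)C
F5 | step 11 | diazoacetate of dienol 15 | [N-]=[N+]=CC(=O)O[C@@H](C[C@](C)(O[Si](CC)(CC)CC)C#C[Si](C)(C)C)/C=C/C=C(C)\CO[Si](C)(C)C(C)(C)C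
F6 | step 11 | des-phosphono analogue of 19 (C11–H), (1S,4S,5R,6R)-3-oxabicyclo[3.1.0]hexan-2-one | O=C1O[C@@H](C[C@](C)(O[Si](CC)(CC)CC)C#C[Si](C)(C)C)[C@@H]2[C@@H](/C=C(C)\CO[Si](C)(C)C(C)(C)C)[C@H]12
F7 | step 20 | terminal alkyne diol: (1S,2Z)-4-hydroxy-1-{(2S,3R)-2-[(2S)-2-hydroxy-2-methylbut-3-yn-1-yl]-4-methylidene-5-oxooxolan-3-yl}-3-methylbut-2-en-1-yl (2S,3S)-2,3-dimethyloxirane-2-carboxylate | C=C1C(=O)O[C@@H](C[C@](C)(O)C#C)[C@@H]1[C@@H](OC(=O)[C@@]2(C)O[C@H]2C)/C=C(C)\CO
F8 | step 20 | terminal alkyne enal: the 4-oxo analogue of F7 | C=C1C(=O)O[C@@H](C[C@](C)(O)C#C)[C@@H]1[C@@H](OC(=O)[C@@]2(C)O[C@H]2C)/C=C(C)\C=O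
F9 | step 8 | dienol 15 as the mixture of C8 epimers (10S) | OC(C[C@](C)(O[Si](CC)(CC)CC)C#C[Si](C)(C)C)/C=C/C=C(C)\CO[Si](C)(C)C(C)(C)C
F10 | step 8 | (3S,6E,8Z)-10-{[tert-butyl(dimethyl)silyl]oxy}-3,9-dimethyl-3-[(triethylsilyl)oxy]-1-(trimethylsilyl)deca-6,8-dien-1-yn-5-one | O=C(C[C@](C)(O[Si](CC)(CC)CC)C#C[Si](C)(C)C)/C=C/C=C(C)\CO[Si](C)(C)C(C)(C)C
F11 | step 22 | 13-(diethylamino)-11,13-dihydro analogue of 31 (C11 epimers) | CCN(CC)CC1C(=O)O[C@H]2C[C@]3(C)OC(=CC3=O)/C(C)=C\[C@H](OC(=O)[C@@]3(C)O[C@H]3C)[C@H]12
A1 | alternative 1 | thirteen-membered diallyl ether joining C6 and C13 through oxygen, furanone in place | C[C@]12C[C@H](O[Si](C)(C)C(C)(C)C)/C=C(C)/COC/C=C(C)\C(=CC1=O)O2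
A2 | alternative 1 | ten-membered carbocycle with C6 hydroxyl and C7 isopropenyl group | C[C@]12C[C@H](O[Si](C)(C)C(C)(C)C)[C@@H](C(C)=C)[C@@H](O)/C=C(C)\C(=CC1=O)O2
A3 | alternative 2 | dihydropyran diazoketone with the C7-bound silyloxyvinyl group | CC(=[N+]=[N-])C(=O)C[C@@H]1O[C@H](C(=C)O[Si](C)(C)C(C)(C)C)[C@@H](O[Si](C)(C)C(C)(C)C)C=C1C
A4 | alternative 2 | oxa-bridged bicyclic ketone carrying the C7=C8 silyl enol ether | C[C@]12C/C(O[Si](C)(C)C(C)(C)C)=C\[C@@H](O[Si](C)(C)C(C)(C)C)/C=C(C)\[C@H](CC1=O)O2
A5 | alternative 3 | lactone-fused cyclooctenone with the C2=C5 enone alkene | O=C1O[C@H]2C[C@](C)(O[Si](CC)(CC)CC)C(=O)/C=C\[C@H](O[Si](C)(C)C(C)(C)C)[C@@H]2C1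
A6 | alternative 3 | 1-(triisopropylsilyloxy)propyne | CC#CO[Si](C(C)C)(C(C)C)C(C)C
A7 | alternative 3 | ten-membered 3-siloxy dienone | O=C1O[C@H]2C[C@](C)(O[Si](CC)(CC)CC)C(=O)/C=C(O[Si](C(C)C)(C(C)C)C(C)C)/C(C)=C\[C@H](O[Si](C)(C)C(C)(C)C)[C@@H]2C1
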